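A direct plan would take 2-hydroxy-4-methoxybenzaldehyde A1, mask its phenol and aldehyde, lithiate the ring between the two oxygens and add the aryllithium to the O-silylated α-hydroxy Weinreb amide A2 to reach the keto aldehyde A3.
It would then close the pyranone by a Z-selective olefination with lactonisation, remove the silyl group to give the α-ketol coumarin A4, and finish by O-senecioylation.
Weak point, the protecting-group stretch: a MOM ether, a dimethyl acetal and a silyl ether would be put on and taken off, so about half of the operations would build no bond of the target.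
Weak point, the aryl–acyl bond formation: a 2,6-disubstituted aryllithium would have to attack a doubly α-branched amide, so the most crowded C–C bond would rest on the step with the least steric reserve, and its acid work-up would have to cleave the acetal yet spare the MOM and silyl ethers.
Weak point, the final esterification of the free α-ketol A4: the most advanced intermediate, whose α-hydrogen is activated by the aryl ketone, would meet pyridine, DMAP and an acylpyridinium, so enolisation (epimerisation, ketol shift) would threaten the only stereocentre in the last step.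

**Retrosynthetic overview**
Ring B (pyranone) is cut at C4–C4a: it would close last by 6-endo hydroarylation of an aryl propiolate, with C2–C4 coming from propiolic acid.
Ring A (benzene) is cut at C8–C8a and C6–C7: a Diels–Alder/retro-Diels–Alder reaction of 3-hydroxy-2-pyranone (gives C8a with its oxygen, C4a, C5, C6) with the push–pull ynone MeO–C≡C–C(=O)–CH(O-senecioyl)–iPr (gives C7 with OMe and C8 with the whole acyl side chain) would build the ring and expel CO2.
The contiguous C7(OMe)–C8(acyl)–C8a(O) triad of ring A, the most crowded part of the target, would thus be set by the polarity of the two partners and not by an organometallic addition at the most hindered ring position.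
The stereocentre would come from the chiral-pool (R)-α-hydroxy acid and be senecioylated in step 1; the ester of the target serves as its own protecting group, so there is no protecting-group step, no free α-ketol and no late acylation.
Order of ring formation: ring A is created in step 4 from a pyranone that is consumed, and ring B is closed on it in step 6 by a C–C bond.

Key step: step 4

Assumption: (2R)-2-hydroxy-3-methylbutanoic acid (the D-valine-derived hydroxy acid) and 3-hydroxy-2H-pyran-2-one are taken as purchasable; the target descriptor is R, as read from its SMILES.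

**Step 1**
Reactants: 1 (2R)-2-hydroxy-3-methylbutanoic acid; 2 3-methylbut-2-enoyl chloride
Product: 4 (2R)-3-methyl-2-[(3-methylbut-2-enoyl)oxy]butanoic acid, via mixed anhydride 3 (not isolated)
Conditions: 2 (2.2 equiv), neat, 50 °C, N2 sweep; then THF/H2O, rt
Reagents that add atoms: none
Why: O-acylation of the secondary alcohol by the acid chloride without an amine base (so no ketene pathway that could deconjugate the senecioyl group), in which the second equivalent of 2 ties up the carboxyl group as the mixed anhydride 3, followed by hydrolysis of 3 at its less hindered senecioyl carbonyl to return the free acid; no bond at the stereocentre is touched, so R is retained.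

**Step 2**
Reactants: 4 (2R)-3-methyl-2-[(3-methylbut-2-enoyl)oxy]butanoic acid
Product: 5 (2R)-1-[methoxy(methyl)amino]-3-methyl-1-oxobutan-2-yl 3-methylbut-2-enoate
Conditions: MeNHOMe·HCl, EDC·HCl, HOBt (cat.), N-methylmorpholine, CH2Cl2, 0 °C → rt
Reagents that add atoms: N,O-dimethylhydroxylamine hydrochloride, CNOC.Cl
Why: Carbodiimide amide coupling through the HOBt active ester gives the Weinreb amide under near-neutral conditions that should not enolise the α-acyloxy acid derivative.

**Step 3**
Reactants: 5 (2R)-1-[methoxy(methyl)amino]-3-methyl-1-oxobutan-2-yl 3-methylbut-2-enoate; 6 2-chloro-1,1-dimethoxyethane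
Product: 8 (4R)-1-methoxy-5-methyl-3-oxohex-1-yn-4-yl 3-methylbut-2-enoate, via lithium methoxyacetylide 7 (not isolated)
Conditions: 6 (1.5 equiv), Et2NH (4.5 equiv), n-BuLi (4.4 equiv), THF, 0 °C; then 5, −78 °C; inverse quench into cold aq. NaH2PO4/Et2O
Reagents that add atoms: none
Why: Two eliminations (MeOH, HCl) and deprotonation of the chloroacetal by LiNEt2 give the acetylide, which adds to the amide in a Weinreb ketone synthesis; the chelated tetrahedral adduct should release the ynone only in the buffered quench, when the amines are protonated, and the weakly basic acetylide should neither enolise the stereocentre nor attack the hindered conjugated ester at −78 °C.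

**Step 4**
Reactants: 8 (4R)-1-methoxy-5-methyl-3-oxohex-1-yn-4-yl 3-methylbut-2-enoate; 9 3-hydroxy-2H-pyran-2-one
Product: 11 (2R)-1-(2-hydroxy-6-methoxyphenyl)-3-methyl-1-oxobutan-2-yl 3-methylbut-2-enoate, via oxabicyclooctadienone cycloadduct 10 (not isolated)
Conditions: 9 (1.5 equiv), PhMe, 110 °C, sealed tube
Reagents that add atoms: none
Why: Thermal [4+2] cycloaddition of the electron-rich diene of 9 (C3=C4–C5=C6) to the acyl-activated triple bond of 8 should give the bridged lactone 10, which loses CO2 by retro-[4+2] at the same temperature and so delivers the benzene ring without an oxidation step; the closest known reaction type is the Diels–Alder/decarboxylation of 2-pyranones, 3-hydroxy-2-pyranone included, with electron-poor alkynes to give arenes. Ring A closes by this intermolecular [4+2], which forms C8–C8a and C6–C7 (coumarin numbering), and becomes aromatic when the O–C(=O) bridge leaves. The step needs one regiochemistry: the hydroxyl on diene terminus C3, together with the lactone carbonyl attached to that carbon, puts the largest HOMO coefficient on C6 (outweighing the acylated ring oxygen there), and both the ketone and the methoxy group put the largest LUMO coefficient on the methoxy-bearing alkyne carbon, so C6 should bond to that carbon and the acyl-bearing carbon to the hydroxyl-bearing carbon, giving the 2-acyl-3-methoxyphenol pattern. Chemoselectivity rests on the ynone being the only activated 2π component, since the senecioate alkene is trisubstituted and conjugated only to an ester. No stereocentre is formed (the bridgehead centres of 10 vanish on aromatisation), and the R centre lies outside the reacting π-system under neutral conditions. A methyl ynol ether has no β-hydrogen on its alkyl group and so cannot fragment to a ketene by a retro-ene reaction at this temperature.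

**Step 5**
Reactants: 11 (2R)-1-(2-hydroxy-6-methoxyphenyl)-3-methyl-1-oxobutan-2-yl 3-methylbut-2-enoate; 12 prop-2-ynoic acid
Product: 13 (2R)-1-[2-methoxy-6-(prop-2-ynoyloxy)phenyl]-3-methyl-1-oxobutan-2-yl 3-methylbut-2-enoate
Conditions: DCC, DMAP (5 mol%), CH2Cl2, −20 → 0 °C
Reagents that add atoms: none
Why: Steglich esterification of the phenol, in which low temperature and only catalytic DMAP should keep conjugate addition of the phenol to the propiolate and enolisation of the α-acyloxy ketone in check.

**Step 6**
Reactants: 13 (2R)-1-[2-methoxy-6-(prop-2-ynoyloxy)phenyl]-3-methyl-1-oxobutan-2-yl 3-methylbut-2-enoate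
Product: 14 (2R)-1-(7-methoxy-2-oxo-2H-chromen-8-yl)-3-methyl-1-oxobutan-2-yl 3-methylbut-2-enoate
Conditions: AuCl3 (5 mol%), AgOTf (15 mol%), ClCH2CH2Cl, 60 °C
Reagents that add atoms: none
Why: Intramolecular hydroarylation of an aryl alkynoate, in which the alkyne activated by cationic trivalent gold is attacked 6-endo-dig by the only free ortho carbon (para to OMe, meta to the acyl group) and protodeauration closes ring B at C4–C4a; the neutral, non-basic conditions should leave the R centre and both esters untouched.

**Compound list**
1 | (2R)-2-hydroxy-3-methylbutanoic acid | OC(=O)[C@H](O)C(C)C | starting material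
2 | 3-methylbut-2-enoyl chloride | CC(C)=CC(=O)Cl | starting material
3 | (2R)-3-methyl-2-[(3-methylbut-2-enoyl)oxy]butanoic 3-methylbut-2-enoic anhydride (formed in the flask) | CC(C)=CC(=O)OC(=O)[C@H](OC(=O)C=C(C)C)C(C)C | intermediate
4 | (2R)-3-methyl-2-[(3-methylbut-2-enoyl)oxy]butanoic acid | OC(=O)[C@H](OC(=O)C=C(C)C)C(C)C | intermediate
5 | (2R)-1-[methoxy(methyl)amino]-3-methyl-1-oxobutan-2-yl 3-methylbut-2-enoate | CON(C)C(=O)[C@H](OC(=O)C=C(C)C)C(C)C | intermediate
6 | 2-chloro-1,1-dimethoxyethane | COC(CCl)OC | starting material
7 | lithium methoxyacetylide (formed in the flask) | [Li]C#COC | intermediate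
8 | (4R)-1-methoxy-5-methyl-3-oxohex-1-yn-4-yl 3-methylbut-2-enoate | COC#CC(=O)[C@H](OC(=O)C=C(C)C)C(C)C | intermediate
9 | 3-hydroxy-2H-pyran-2-one | O=C1OC=CC=C1O | starting material
10 | (2R)-1-(4-hydroxy-6-methoxy-3-oxo-2-oxabicyclo[2.2.2]octa-5,7-dien-5-yl)-3-methyl-1-oxobutan-2-yl 3-methylbut-2-enoate (formed in the flask, both bridgehead diastereomers) | O=C1OC2C=CC1(O)C(C(=O)[C@H](OC(=O)C=C(C)C)C(C)C)=C2OC | intermediate
11 | (2R)-1-(2-hydroxy-6-methoxyphenyl)-3-methyl-1-oxobutan-2-yl 3-methylbut-2-enoate | COc1cccc(O)c1C(=O)[C@H](OC(=O)C=C(C)C)C(C)C | intermediate
12 | prop-2-ynoic acid | C#CC(=O)O | starting material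
13 | (2R)-1-[2-methoxy-6-(prop-2-ynoyloxy)phenyl]-3-methyl-1-oxobutan-2-yl 3-methylbut-2-enoate | COc1cccc(OC(=O)C#C)c1C(=O)[C@H](OC(=O)C=C(C)C)C(C)C | intermediate
14 | (2R)-1-(7-methoxy-2-oxo-2H-chromen-8-yl)-3-methyl-1-oxobutan-2-yl 3-methylbut-2-enoate | COc1ccc2ccc(=O)oc2c1C(=O)[C@H](OC(=O)C=C(C)C)C(C)C | target

**Totals**
Total step count: 6. Longest linear sequence: 6 steps (1 → 4 → 5 → 8 → 11 → 13 → 14).

**Steps most likely to fail**

First, the cycloaddition of step 4. The donor-substituted triple bond may be too weak a dienophile at a temperature the stereocentre tolerates, the enolic hydroxyl of 9 may add across the ynone instead of the diene reacting at carbon, or the α-acyloxy ketone may epimerise on long heating. The fallback sets out from acid 4 and does not build the ring but takes it from an aryne. 3-Methoxy-2-(trimethylsilyl)phenyl trifluoromethanesulfonate F1 with CsF in THF at about 125 °C in a sealed tube would release 3-methoxybenzyne F2. The carboxylate of 4 would add to the carbon of F2 remote from the methoxy group, and the aryl anion next to OMe would attack the carboxyl carbonyl. The aryne thus inserts into the acyl C–O bond and gives the o-hydroxyaryl ketone 11, where the route is rejoined; the configurational integrity of the α-centre under fluoride would have to be checked.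

Second, the ynone formation of step 3. Lithium methoxide or the acetylide may cleave the senecioate, diethylamine or N,O-dimethylhydroxylamine may add to the push–pull ynone during the quench, and the ynol ether may be hydrated on contact with aqueous acid or silica. The fallback sets out from acid 4. Oxalyl chloride with catalytic DMF in CH2Cl2 would give the acid chloride (2R)-1-chloro-3-methyl-1-oxobutan-2-yl 3-methylbut-2-enoate F3. Tributyl(methoxyethynyl)stannane F4, made beforehand from acetylide 7 and Bu3SnCl and distilled, would be coupled with F3 under PdCl2(PPh3)2 catalysis in toluene (Stille acylation). This forms ynone 8 under neutral, amine-free and water-free conditions, and the route is rejoined at 8.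

Third, the hydroarylation of step 6. Auration and attack by the arene may be slow because the ring carries an acyl group and an ester oxygen, so hydration or oligomerisation of the terminal alkyne could take over. The fallback sets out from phenol 11 and closes ring B at C3=C4 instead. Ortho-formylation with Cl2CHOMe and TiCl4 in CH2Cl2 (Rieche formylation; the titanium phenoxide directs to the free ortho position, which is also para to OMe) would give (2R)-1-(3-formyl-2-hydroxy-6-methoxyphenyl)-3-methyl-1-oxobutan-2-yl 3-methylbut-2-enoate F5. (Triphenylphosphoranylidene)ketene in toluene at 80 °C would acylate the phenol of F5 to the ester ylide 6-formyl-3-methoxy-2-[(2R)-3-methyl-2-[(3-methylbut-2-enoyl)oxy]butanoyl]phenyl (triphenyl-λ5-phosphanylidene)acetate F6. The intramolecular Wittig reaction of F6 with the neighbouring aldehyde would give 14 directly, so the route is rejoined at the target.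

**Further compounds**
F1 | step 4 | 3-methoxy-2-(trimethylsilyl)phenyl trifluoromethanesulfonate | COc1cccc(OS(=O)(=O)C(F)(F)F)c1[Si](C)(C)C
F2 | step 4 | 3-methoxybenzyne | COC1=CC=CC#C1
F3 | step 3 | (2R)-1-chloro-3-methyl-1-oxobutan-2-yl 3-methylbut-2-enoate | ClC(=O)[C@H](OC(=O)C=C(C)C)C(C)C
F4 | step 3 | tributyl(methoxyethynyl)stannane | CCCC[Sn](CCCC)(CCCC)C#COC
F5 | step 6 | (2R)-1-(3-formyl-2-hydroxy-6-methoxyphenyl)-3-methyl-1-oxobutan-2-yl 3-methylbut-2-enoate | COc1ccc(C=O)c(O)c1C(=O)[C@H](OC(=O)C=C(C)C)C(C)C
F6 | step 6 | 6-formyl-3-methoxy-2-[(2R)-3-methyl-2-[(3-methylbut-2-enoyl)oxy]butanoyl]phenyl (triphenyl-λ5-phosphanylidene)acetate | COc1ccc(C=O)c(OC(=O)C=P(c2ccccc2)(c2ccccc2)c2ccccc2)c1C(=O)[C@H](OC(=O)C=C(C)C)C(C)C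
A1 | direct plan | 2-hydroxy-4-methoxybenzaldehyde | COc1ccc(C=O)c(O)c1
A2 | direct plan | (2R)-2-{[tert-butyl(dimethyl)silyl]oxy}-N-methoxy-N,3-dimethylbutanamide | CON(C)C(=O)[C@H](O[Si](C)(C)C(C)(C)C)C(C)C
A3 | direct plan | 3-[(2R)-2-{[tert-butyl(dimethyl)silyl]oxy}-3-methylbutanoyl]-4-methoxy-2-(methoxymethoxy)benzaldehyde | COCOc1c(C=O)ccc(OC)c1C(=O)[C@H](O[Si](C)(C)C(C)(C)C)C(C)C
A4 | direct plan | 8-[(2R)-2-hydroxy-3-methylbutanoyl]-7-methoxy-2H-chromen-2-one | COc1ccc2ccc(=O)oc2c1C(=O)[C@H](O)C(C)C
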